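**Remarks on the chemistry (assumptions)**

- 4-Benzyloxy-3-methoxybenzaldehyde (16) and (E)-3-(pinacolboryl)prop-2-en-1-ol (12) are treated as catalogue compounds. "Pinacolboryl" means 4,4,5,5-tetramethyl-1,3,2-dioxaborolan-2-yl.
- Locants: lactone C3 (α) carries the ring B benzyl group and C4 (β) the ring A benzyl group. C7/C8/C9 are the carbinol carbon, the aryl-bearing carbon and the CH2OH carbon of the open arm. C7'/C8'/C9' are the corresponding atoms of the closed arm (C2, C3 and CH2OH of the dihydrofuran).
- A re-derivation of all descriptors shows target, 15 and 18 to be mutually consistent: lactone (3S,4S) trans, open arm (7S,8S), dihydrofuran (2R,3S) trans, both arms of 18 (1S,2R). No structure needed correction.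
- The protecting-group pair of 15 (ring A O-benzyl, ring B O-triisopropylsilyl) is kept. The bulky silyl group is chosen so that the ether survives aqueous phosphate at 70 °C. Ring closure is placed before the vinyl groups are cleaved, because a primary C9'–OH would compete as electrophile in a 5-exo closure.
- The catalyst antipodes in steps 6 and 11 are assigned by analogy with the established sense of induction of each catalyst class. Each would be confirmed on the first intermediate it produces, and the mirror-image catalyst used if needed.

## Structural features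

The target is a trans-α,β-dibenzyl-γ-butyrolactone, (3S,4S), in which the C4 benzyl group carries ring A and the C3 benzyl group carries ring B. Ring A is a 2-hydroxy-3-methoxyphenyl unit joined through C5 to the lactone CH2; at C1 it bears an open arm, C8H(C9H2OH)–C7H(OH)–guaiacyl, with adjacent stereocentres (7S,8S). Ring B is the benzo ring of a trans-(2R,3S)-2-guaiacyl-3-hydroxymethyl-7-methoxy-2,3-dihydrobenzofuran, joined through its C5 to the other lactone CH2. The six stereocentres therefore form three adjacent pairs separated by CH2–arene spacers, so no pair can control another. Fragile sites are the p-hydroxybenzylic alcohol C7–OH and the benzylic ring ether C2–O1 (acid ionisation, hydrogenolysis), the epimerisable lactone C3, three free phenols on electron-rich arenes and the two 1,3-dioxygenated arms. The real difficulty is to set the absolute configuration of two remote arms that are diastereomeric with each other without a separate synthesis for each. The feature the key step uses is that both arenes carry, ortho to their phenolic oxygen, the same aryl–C8H(C9H2OH)–C7H(O)–guaiacyl unit: it is open as a diol on ring A and closed through O1–C2 on ring B, and the two differ in configuration only at the oxygen-bearing benzylic carbon (C7 against C2). One twofold C7–C8 bond formation can thus build both, and the difference is restored by inversion on ring closure.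

## Logic of the disconnections

**24 ⇒ 23.** The three phenolic O–CH2Ph bonds are the last to be broken, so three O-benzyl groups are added in the backward sense. Free phenols would not survive enolate, palladium and ozone chemistry, and two of them sit para to benzylic C–O bonds that ionise once the phenol is free. The gain is a single neutral unmasking at the end. The demand is that hydrogenolysis stop at the aryl benzyl ethers and spare C7–OH and the C2–O1 ring bond.

**23 ⇒ 20 (through 22 and 21).** Each hydroxymethyl carbon C9 and C9' is traced back to the inner carbon of a vinyl group, the forward cut being the C=C bond. An aryl-CH(vinyl) unit next to a carbinol is the retron of an allylboration, so both arms become homoallylic alcohol-type units. The forward cleavage and reduction must leave five electron-rich arenes and the lactone untouched and must not let the α-aryl aldehyde stage epimerise.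

**20 ⇒ 19 ⇒ 18.** The O1–C2 bond of the dihydrofuran is cut with inversion at C2, and the ring B phenol is masked as its silyl ether. After this cut both arms have the same constitution and the same (1S,2R) configuration, so one reagent can install both. The forward closure of 19 must be a displacement at C7' by the only free phenol with inversion (or at least trans-selective), while the ring A arm carbinol, which has no internal nucleophile, is left alone.

**18 ⇒ 15 + 16 (two equivalents).** Both C7–C8 bonds are cut. This divides the molecule into a lactone core and two identical aldehyde units and removes four stereocentres in one operation. The forward step must give the same anti, same-handed result at two remote boronates, which requires one catalyst, pure (E)-geometry and a catalysed rate well above the background rate.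

**15 ⇒ 13 + 14.** The two allylic C–B bonds are cut to allylic C–OH bonds. Allylic alcohols are robust and easy to purify, and the boron is introduced only one step before it is used. The forward borylation must be linear- and (E)-selective at both sites and must tolerate the lactone and the aryl silyl ether.

**13 ⇒ 11 + 12.** The two aryl–alkenyl bonds are cut to aryl bromides. Both bromides then come from the same brominated vanillin, and the three-carbon units come from one reagent with fixed (E)-geometry. The forward twofold coupling must work at bromides flanked by an ortho oxygen substituent, with a base that spares the lactone and the silyl ether.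

**11 ⇒ 10 + 4.** The C3–CH2 bond at the lactone α-carbon is cut. This is the classical dibenzylbutyrolactone disconnection: it separates the ring A and ring B halves, and the C3 configuration follows from C4 by substrate control. The forward alkylation must occur anti to the C4 substituent and without metal–halogen exchange at the aryl bromides.

**10 ⇒ 8 ⇒ 7 ⇒ 5 + 6 (through 9).** The lactone O–CH2 bond is opened to a succinate half-ester, the C4 stereocentre is traced back to an alkene, and the alkene to a condensation of aldehyde and succinate. This reduces the only stereocentre of 10 to a catalytic hydrogenation of a well-studied substrate class. The hydrogenation must tolerate an aryl bromide and a benzyl ether, and the reduction must distinguish ester from carboxylate.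

**4 ⇒ 3 ⇒ 2 ⇒ 1 and 5 ⇒ 1.** Both arenes go back to 1, which already holds bromine, methoxy, phenol and a one-carbon handle in the right positions. The only difference between the two halves is the phenol protecting group, chosen so that fluoride later addresses ring B alone.

## Other disconnections considered

**Alternative 1:** The cut runs through ring B itself: the C3a–C7a and C4–C5 bonds of the benzofuran are broken, leading back to the pyridazinyl ether A1, whose O-tether ends in a terminal alkyne. In the forward sense the alkyne of A1 adds across C3 and C6 of the diazine in an intramolecular inverse-electron-demand [4+2] cycloaddition. The bicyclic adduct then expels its N–N bridge, so the benzene ring and the dihydrofuran of A2 appear together.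
- In favour: the substitution pattern of ring B is written into the heterocycle. Both dihydrofuran stereocentres are made beforehand on an open chain and are not touched by the annulation.
- Better than the chosen plan on one point: no displacement with inversion at an ionisable benzylic carbon is needed, there is no question of which carbinol gets activated, and C9' arrives already as a silyl ether, so this arm needs no oxidative cleavage.
- Against: an alkoxy- and methoxy-substituted pyridazine is a weak azadiene. The cycloaddition would be expected to need prolonged heating well above 150 °C, where a benzylic ether of an electron-rich arene can fragment or migrate to nitrogen.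
- Against: A1 needs its own asymmetric construction of an anti propargylic carbinol and a regioselective substitution on a dihalogenated diazine.
- Against: A2 solves only the ring B arm. Its aryl chloride, deactivated by two oxygen substituents, must still be joined to a lactone-bearing CH2 by an sp2–sp3 coupling, and the ring A arm and the lactone remain open problems.
- Comparison: the alternative is a pericyclic step that creates no stereocentre; the chosen step is a closed-transition-state addition that creates four. The alternative does not use the kinship of the two arms and would be clearly longer.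

**Alternative 2:** The C8–C9 bond and the benzylic C7–O bond of the ring A arm are cut, leading back to the (E)-stilbene A3 and two molecules of formaldehyde A5. In the forward sense A5, activated inside a confined chiral imidodiphosphorimidate acid, attacks the alkene carbon next to ring A. The positive charge developing at the guaiacyl-bearing carbon is captured by the oxygen of a second A5 unit, and the trans-dioxane A4 closes with both arm stereocentres set.
- In favour, and better than the chosen plan on this point: the arm arrives at the correct oxidation level with its diol already protected, from the cheapest C1 unit, with no vinyl group, no ozone and no α-aryl aldehyde stage.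
- Equal: two adjacent stereocentres are set in one catalyst-controlled step, as in the chosen plan.
- Against: both alkene carbons are benzylic, so the regiochemistry rests only on the electronic bias between the pivalate-bearing ring A and the benzyloxy-bearing guaiacyl ring.
- Against: internal diaryl alkenes are less reactive than the terminal aryl alkenes for which this catalysis is established.
- Against: the methylene acetal of A4 needs strong acid for removal, which endangers C7 once its para oxygen is free.
- Against: the lactone α-benzylation must still follow with the dioxane in place, and only the ring A arm is made; the ring B arm would need a second, different sequence and its own ring closure.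
- Comparison: per arm the step count is comparable, but two different arm syntheses make the whole route longer than the two-directional plan.

**Alternative 3:** The O–CH2 bond of the lactone is cut, leading back to the prochiral cyclobutanone A6. In the forward sense a Baeyer–Villiger oxidation with hydrogen peroxide A8 under a chiral phosphoric acid, or with a Baeyer–Villiger monooxygenase, inserts oxygen next to one of the two enantiotopic CH2 groups and gives the lactone A7 with its stereocentre set. A7 is the same compound as 10.
- In favour: one strain-driven catalytic step with a cheap oxidant.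
- Better on one point: the step is free of precious metals.
- Equal on step count: A6 needs about three steps of ketene cycloaddition chemistry, about as many as steps 5 to 7 need from 5. Because A7 is identical with 10, it could replace steps 5 to 7 without any change downstream.
- Against: the enantiotopic CH2 groups lie far from the arene, so the acid-catalysed variant is typically less selective for 3-benzyl than for 3-aryl cyclobutanones, and acceptance of a bulky trisubstituted benzyl group by an enzyme is uncertain.
- Comparison: this alternative addresses only the lactone and says nothing about the arms, so it complements the chosen key step instead of competing with it. The hydrogenation route is kept because its substrate class (arylidenesuccinate half-esters) is the better established one.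

Key step: step 11

## Route

Step 1
Reactants: 1 5-bromovanillin (3-bromo-4-hydroxy-5-methoxybenzaldehyde)
Product: 2 3-bromo-5-methoxy-4-(triisopropylsilyloxy)benzaldehyde
Conditions: TIPSCl, imidazole, DMAP (cat.), DMF, rt
Reagents that add atoms: chlorotriisopropylsilane, CC(C)[Si](Cl)(C(C)C)C(C)C
Why: Silyl ether formation on an acidic phenol (para formyl, ortho bromine); the bulky triisopropylsilyl group is chosen so that the ether, later flanked by two ortho substituents, survives aqueous base and is cleaved only by fluoride.

Step 2
Reactants: 2 3-bromo-5-methoxy-4-(triisopropylsilyloxy)benzaldehyde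
Product: 3 [3-bromo-5-methoxy-4-(triisopropylsilyloxy)phenyl]methanol
Conditions: NaBH4, MeOH/THF, 0 °C
Reagents that add atoms: none
Why: Borohydride reduction of an aryl aldehyde; the aryl bromide and the hindered aryl silyl ether are inert at 0 °C.

Step 3
Reactants: 3 [3-bromo-5-methoxy-4-(triisopropylsilyloxy)phenyl]methanol
Product: 4 3-bromo-5-methoxy-4-(triisopropylsilyloxy)benzyl bromide
Conditions: CBr4, PPh3, CH2Cl2, 0 °C
Reagents that add atoms: carbon tetrabromide, BrC(Br)(Br)Br
Why: Appel reaction under neutral conditions, which avoids the acid that would ionise a p-silyloxybenzylic bromide; the bromide is used directly in step 8.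

Step 4
Reactants: 1 5-bromovanillin
Product: 5 4-benzyloxy-3-bromo-5-methoxybenzaldehyde
Conditions: BnBr, K2CO3, DMF, 60 °C
Reagents that add atoms: benzyl bromide, BrCc1ccccc1
Why: Williamson etherification of the phenoxide; benzyl is orthogonal to the silyl ether of the ring B half and stable to every later step before the last.

Step 5
Reactants: 5 4-benzyloxy-3-bromo-5-methoxybenzaldehyde, 6 dimethyl succinate
Product: 7 (E)-4-(4-benzyloxy-3-bromo-5-methoxyphenyl)-3-(methoxycarbonyl)but-3-enoic acid
Conditions: NaOMe, MeOH, reflux; then aq. HCl
Reagents that add atoms: none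
Why: Stobbe condensation: aldol addition of the succinate enolate to the non-enolisable aldehyde, lactonisation and eliminative ring opening give the arylidene half-ester, with the conjugated ester retained and the remote ester converted to the acid; the (E)-isomer predominates.

Step 6
Reactants: 7 (E)-4-(4-benzyloxy-3-bromo-5-methoxyphenyl)-3-(methoxycarbonyl)but-3-enoic acid
Product: 8 (3S)-4-(4-benzyloxy-3-bromo-5-methoxyphenyl)-3-(methoxycarbonyl)butanoic acid
Conditions: H2 (5 atm), [Rh(cod)((R,R)-Et-DuPhos)]BF4 (0.5 mol%), NaOMe (10 mol%), MeOH, rt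
Reagents that add atoms: none
Why: Asymmetric hydrogenation of an itaconate-type half-ester: the carboxylate and the alkene chelate rhodium and the C2-symmetric bisphospholane selects the alkene face, which sets the future lactone C4 as (S) (the (R,R)-ligand is expected to give this antipode by analogy with enamide reductions); cationic rhodium–bisphosphine catalysts leave aryl bromides and benzyl ethers untouched.

Step 7
Reactants: 8 (3S)-4-(4-benzyloxy-3-bromo-5-methoxyphenyl)-3-(methoxycarbonyl)butanoic acid
Product: 10 (4S)-4-(4-benzyloxy-3-bromo-5-methoxybenzyl)dihydrofuran-2(3H)-one, via hydroxy acid 9 (not isolated)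
Conditions: KOH (1 equiv), EtOH, 0 °C; CaCl2, NaBH4, −10 °C to rt; then 2 M HCl, rt
Reagents that add atoms: none
Why: Chemoselective borohydride reduction: calcium borohydride formed in the flask reduces the methyl ester while the potassium carboxylate is inert, and acidification lactonises the γ-hydroxy acid; the stereocentre is not involved.

Step 8
Reactants: 10 (4S)-4-(4-benzyloxy-3-bromo-5-methoxybenzyl)dihydrofuran-2(3H)-one, 4 3-bromo-5-methoxy-4-(triisopropylsilyloxy)benzyl bromide
Product: 11 (3S,4S)-4-(4-benzyloxy-3-bromo-5-methoxybenzyl)-3-[3-bromo-5-methoxy-4-(triisopropylsilyloxy)benzyl]dihydrofuran-2(3H)-one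
Conditions: LiN(SiMe3)2 (1.1 equiv), THF, −78 °C; then 4, DMPU, −78 to −30 °C
Reagents that add atoms: none
Why: Enolate alkylation of a β-substituted butyrolactone: the benzyl bromide approaches the lithium enolate anti to the C4 benzyl group, which sets C3 as (S) and gives the trans lactone by substrate control; an amide base at −78 °C does not exchange with the aryl bromides.

Step 9
Reactants: 11 (3S,4S)-dibromo lactone, 12 (E)-3-(pinacolboryl)prop-2-en-1-ol (2.6 equiv)
Product: 13 (3S,4S)-4-{4-(benzyloxy)-3-[(E)-3-hydroxyprop-1-enyl]-5-methoxybenzyl}-3-{3-[(E)-3-hydroxyprop-1-enyl]-5-methoxy-4-(triisopropylsilyloxy)benzyl}dihydrofuran-2(3H)-one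
Conditions: Pd(OAc)2 (5 mol%), SPhos (10 mol%), K3PO4, toluene/H2O (10:1), 70 °C; work-up at pH 4
Reagents that add atoms: none
Why: Twofold Suzuki–Miyaura coupling: the dialkylbiarylphosphine allows oxidative addition at both ortho-oxygenated bromides and the alkenylboronate transfers with retention of (E)-geometry; mild phosphate spares the hindered silyl ether, the slightly acidic work-up recloses any opened lactone, and C3 cannot be degraded because trans is the stable arrangement.

Step 10
Reactants: 13 bis(cinnamyl alcohol) lactone, 14 bis(pinacolato)diboron (2.6 equiv)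
Product: 15 (3S,4S)-4-{4-(benzyloxy)-3-methoxy-5-[(E)-3-(pinacolboryl)prop-1-enyl]benzyl}-3-{3-methoxy-5-[(E)-3-(pinacolboryl)prop-1-enyl]-4-(triisopropylsilyloxy)benzyl}dihydrofuran-2(3H)-one
Conditions: Pd(MeCN)4(BF4)2 (10 mol%), DMSO/MeOH (1:1), 50 °C
Reagents that add atoms: none
Why: Palladium-catalysed allylic borylation of allylic alcohols with a diboron reagent: the hydroxyl group is activated in the flask, an aryl-substituted π-allylpalladium species forms, and boron is delivered to the unsubstituted terminus, which gives the linear (E)-γ-aryl allylboronate at both sites; lactone and aryl silyl ether are inert.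

Step 11
Reactants: 15 bis[(E)-γ-aryl allyl pinacolboronate] lactone, 16 4-benzyloxy-3-methoxybenzaldehyde (2.6 equiv)
Product: 18 (3S,4S)-4-{4-(benzyloxy)-3-[(1S,2R)-1-(4-benzyloxy-3-methoxyphenyl)-1-hydroxybut-3-en-2-yl]-5-methoxybenzyl}-3-{3-[(1S,2R)-1-(4-benzyloxy-3-methoxyphenyl)-1-hydroxybut-3-en-2-yl]-5-methoxy-4-(triisopropylsilyloxy)benzyl}dihydrofuran-2(3H)-one, via bis(O-pinacolboryl) adduct 17 (not isolated)
Conditions: (S)-TRIP [(S)-3,3'-bis(2,4,6-triisopropylphenyl)-1,1'-binaphthalene-2,2'-diyl hydrogen phosphate] (10 mol%), 4 Å MS, toluene, −20 °C to rt; then aq. NaHCO3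
Reagents that add atoms: none
Why: Catalytic asymmetric allylboration run twice: each (E)-γ-aryl allylboronate of 15 adds through a closed six-membered chair transition state in which boron binds the aldehyde oxygen and the γ-carbon attacks the carbonyl carbon, the double bond moving to the terminal vinyl position. The phosphoric acid hydrogen-bonds to a boronate oxygen, which accelerates the addition and fixes the aldehyde face. The closest known reaction type is the chiral phosphoric acid-catalysed anti-selective crotylboration of aromatic aldehydes with (E)-crotyl pinacolboronate. No ring is closed. C7 and C7' (both S) are set by the catalyst, the (S)-acid being chosen because the (R)-acid is known to give (R)-carbinols from aryl aldehydes; C8 and C8' are set relative to them by the (E)-geometry, since the γ-aryl group and the aldehyde aryl group both lie equatorial in the chair, which gives the anti (1S,2R) arrangement in both arms. The step needs the catalysed path to outrun the uncatalysed one, which the low thermal reactivity of γ-aryl pinacolboronates at or below room temperature secures, and it needs both arms to react alike, which their separation by the lactone core and their near-identical ortho-alkoxyaryl surroundings secure. The aldehyde is non-enolisable and is used in excess so that the second addition goes to completion; the O-boryl groups of 17 are hydrolysed on work-up.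

Step 12
Reactants: 18 bis(anti homoallylic alcohol) with ring B O-triisopropylsilyl
Product: 19 (3S,4S)-4-{4-(benzyloxy)-3-[(1S,2R)-1-(4-benzyloxy-3-methoxyphenyl)-1-hydroxybut-3-en-2-yl]-5-methoxybenzyl}-3-{4-hydroxy-3-[(1S,2R)-1-(4-benzyloxy-3-methoxyphenyl)-1-hydroxybut-3-en-2-yl]-5-methoxybenzyl}dihydrofuran-2(3H)-one
Conditions: TBAF (1.2 equiv), AcOH (1.2 equiv), THF, 0 °C
Reagents that add atoms: none
Why: Fluoride desilylation of an aryl silyl ether; acetic acid buffers the phenoxide so that the lactone and its C3 centre are not exposed to base, and the three benzyl ethers are untouched, so only ring B carries a free phenol.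

Step 13
Reactants: 19 ring B phenol diol
Product: 20 (3S,4S)-4-{4-(benzyloxy)-3-[(1S,2R)-1-(4-benzyloxy-3-methoxyphenyl)-1-hydroxybut-3-en-2-yl]-5-methoxybenzyl}-3-{[(2R,3R)-2-(4-benzyloxy-3-methoxyphenyl)-7-methoxy-3-vinyl-2,3-dihydrobenzofuran-5-yl]methyl}dihydrofuran-2(3H)-one
Conditions: PPh3 (1.1 equiv), DIAD (1.1 equiv, slow addition), toluene, 0 °C
Reagents that add atoms: none
Why: Intramolecular Mitsunobu etherification: the phenol is the only acidic partner and displaces the oxyphosphonium group at C7' in a 5-exo-tet closure with inversion, which converts the anti arm into the trans (2R) dihydrofuran; even an ion-pair pathway would close trans to the C3 vinyl group. The ring A arm carbinol has no internal nucleophile, and with a near-stoichiometric amount of reagent it is expected to be recovered unchanged.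

Step 14
Reactants: 20 divinyl dihydrobenzofuran lactone
Product: 23 (3S,4S)-4-{4-(benzyloxy)-3-[(1S,2S)-1-(4-benzyloxy-3-methoxyphenyl)-1,3-dihydroxypropan-2-yl]-5-methoxybenzyl}-3-{[(2R,3S)-2-(4-benzyloxy-3-methoxyphenyl)-3-(hydroxymethyl)-7-methoxy-2,3-dihydrobenzofuran-5-yl]methyl}dihydrofuran-2(3H)-one, via bis(1,2,4-trioxolane) 21 (not isolated), via dialdehyde 22 (not isolated)
Conditions: O3, CH2Cl2, Sudan Red 7B (indicator), −78 °C; then MeOH, NaBH4, −78 to 0 °C
Reagents that add atoms: ozone, [O-][O+]=O
Why: Ozonolysis with reductive work-up: the terminal vinyl groups react faster than the alkoxyarenes and the dye marks the end point; borohydride reduces the ozonides through the aldehydes to the primary alcohols in the cold, so the α-aryl aldehyde stage has no time to epimerise at C8 or C8', and the lactone is not reduced at 0 °C.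

Step 15
Reactants: 23 tri-O-benzyl ether of the target
Product: 24 (3S,4S)-4-{3-[(1S,2S)-1,3-dihydroxy-1-(4-hydroxy-3-methoxyphenyl)propan-2-yl]-4-hydroxy-5-methoxybenzyl}-3-{[(2R,3S)-2-(4-hydroxy-3-methoxyphenyl)-3-(hydroxymethyl)-7-methoxy-2,3-dihydrobenzofuran-5-yl]methyl}dihydrofuran-2(3H)-one (CNP0199264.1)
Conditions: H2 (1 atm), 10% Pd/C, EtOAc/MeOH, rt, stopped at full conversion
Reagents that add atoms: none
Why: Catalytic hydrogenolysis of three aryl benzyl ethers; under neutral conditions at ambient pressure these cleave much faster than the benzylic C7–OH or the C2–O1 ring bond, and no stereocentre is touched.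

## Compound list

1 | 5-bromovanillin (3-bromo-4-hydroxy-5-methoxybenzaldehyde) | COc1cc(C=O)cc(Br)c1O | starting material
2 | 3-bromo-5-methoxy-4-(triisopropylsilyloxy)benzaldehyde | COc1cc(C=O)cc(Br)c1O[Si](C(C)C)(C(C)C)C(C)C | intermediate
3 | [3-bromo-5-methoxy-4-(triisopropylsilyloxy)phenyl]methanol | COc1cc(CO)cc(Br)c1O[Si](C(C)C)(C(C)C)C(C)C | intermediate
4 | 3-bromo-5-methoxy-4-(triisopropylsilyloxy)benzyl bromide | COc1cc(CBr)cc(Br)c1O[Si](C(C)C)(C(C)C)C(C)C | intermediate
5 | 4-benzyloxy-3-bromo-5-methoxybenzaldehyde | COc1cc(C=O)cc(Br)c1OCc1ccccc1 | intermediate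
6 | dimethyl succinate | COC(=O)CCC(=O)OC | starting material
7 | (E)-4-(4-benzyloxy-3-bromo-5-methoxyphenyl)-3-(methoxycarbonyl)but-3-enoic acid | COC(=O)/C(CC(=O)O)=C/c1cc(OC)c(OCc2ccccc2)c(Br)c1 | intermediate
8 | (3S)-4-(4-benzyloxy-3-bromo-5-methoxyphenyl)-3-(methoxycarbonyl)butanoic acid | COc1cc(C[C@@H](CC(=O)O)C(=O)OC)cc(Br)c1OCc1ccccc1 | intermediate
9 | (3S)-4-(4-benzyloxy-3-bromo-5-methoxyphenyl)-3-(hydroxymethyl)butanoic acid (not isolated) | COc1cc(C[C@@H](CC(=O)O)CO)cc(Br)c1OCc1ccccc1 | intermediate
10 | (4S)-4-(4-benzyloxy-3-bromo-5-methoxybenzyl)dihydrofuran-2(3H)-one | COc1cc(C[C@@H]2COC(=O)C2)cc(Br)c1OCc1ccccc1 | intermediate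
11 | (3S,4S)-4-(4-benzyloxy-3-bromo-5-methoxybenzyl)-3-[3-bromo-5-methoxy-4-(triisopropylsilyloxy)benzyl]dihydrofuran-2(3H)-one | COc1cc(C[C@@H]2COC(=O)[C@H]2Cc2cc(OC)c(O[Si](C(C)C)(C(C)C)C(C)C)c(Br)c2)cc(Br)c1OCc1ccccc1 | intermediate
12 | (E)-3-(4,4,5,5-tetramethyl-1,3,2-dioxaborolan-2-yl)prop-2-en-1-ol | OC/C=C/B1OC(C)(C)C(C)(C)O1 | starting material
13 | (3S,4S)-4-{4-(benzyloxy)-3-[(E)-3-hydroxyprop-1-enyl]-5-methoxybenzyl}-3-{3-[(E)-3-hydroxyprop-1-enyl]-5-methoxy-4-(triisopropylsilyloxy)benzyl}dihydrofuran-2(3H)-one | COc1cc(C[C@@H]2COC(=O)[C@H]2Cc2cc(OC)c(O[Si](C(C)C)(C(C)C)C(C)C)c(/C=C/CO)c2)cc(/C=C/CO)c1OCc1ccccc1 | intermediate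
14 | bis(pinacolato)diboron | CC1(C)OB(OC1(C)C)B1OC(C)(C)C(C)(C)O1 | starting material
15 | (3S,4S)-4-{4-(benzyloxy)-3-methoxy-5-[(E)-3-(pinacolboryl)prop-1-enyl]benzyl}-3-{3-methoxy-5-[(E)-3-(pinacolboryl)prop-1-enyl]-4-(triisopropylsilyloxy)benzyl}dihydrofuran-2(3H)-one | CC1(C)OB(C/C=C/c2cc(C[C@@H]3COC(=O)[C@H]3Cc3cc(OC)c(O[Si](C(C)C)(C(C)C)C(C)C)c(/C=C/CB4OC(C)(C)C(C)(C)O4)c3)cc(OC)c2OCc2ccccc2)OC1(C)C | intermediate
16 | 4-benzyloxy-3-methoxybenzaldehyde | COc1cc(C=O)ccc1OCc1ccccc1 | starting material
17 | bis(O-pinacolboryl) derivative of 18 at both carbinol oxygens (not isolated) | COc1cc([C@@H](OB5OC(C)(C)C(C)(C)O5)[C@H](C=C)c2cc(C[C@@H]3COC(=O)[C@H]3Cc3cc(OC)c(O[Si](C(C)C)(C(C)C)C(C)C)c(c3)[C@@H](C=C)[C@H](OB6OC(C)(C)C(C)(C)O6)c3ccc(OCc4ccccc4)c(OC)c3)cc(OC)c2OCc2ccccc2)ccc1OCc1ccccc1 | intermediate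
18 | (3S,4S)-4-{4-(benzyloxy)-3-[(1S,2R)-1-(4-benzyloxy-3-methoxyphenyl)-1-hydroxybut-3-en-2-yl]-5-methoxybenzyl}-3-{3-[(1S,2R)-1-(4-benzyloxy-3-methoxyphenyl)-1-hydroxybut-3-en-2-yl]-5-methoxy-4-(triisopropylsilyloxy)benzyl}dihydrofuran-2(3H)-one | COc1cc([C@@H](O)[C@H](C=C)c2cc(C[C@@H]3COC(=O)[C@H]3Cc3cc(OC)c(O[Si](C(C)C)(C(C)C)C(C)C)c(c3)[C@@H](C=C)[C@H](O)c3ccc(OCc4ccccc4)c(OC)c3)cc(OC)c2OCc2ccccc2)ccc1OCc1ccccc1 | intermediate
19 | ring B phenol of 18 (silyl group removed; both arms (1S,2R)) | COc1cc([C@@H](O)[C@H](C=C)c2cc(C[C@@H]3COC(=O)[C@H]3Cc3cc(OC)c(O)c(c3)[C@@H](C=C)[C@H](O)c3ccc(OCc4ccccc4)c(OC)c3)cc(OC)c2OCc2ccccc2)ccc1OCc1ccccc1 | intermediate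
20 | (3S,4S)-4-{4-(benzyloxy)-3-[(1S,2R)-1-(4-benzyloxy-3-methoxyphenyl)-1-hydroxybut-3-en-2-yl]-5-methoxybenzyl}-3-{[(2R,3R)-2-(4-benzyloxy-3-methoxyphenyl)-7-methoxy-3-vinyl-2,3-dihydrobenzofuran-5-yl]methyl}dihydrofuran-2(3H)-one | COc1cc([C@@H](O)[C@H](C=C)c2cc(C[C@@H]3COC(=O)[C@H]3Cc3cc(OC)c4c(c3)[C@@H](C=C)[C@H](c3ccc(OCc5ccccc5)c(OC)c3)O4)cc(OC)c2OCc2ccccc2)ccc1OCc1ccccc1 | intermediate
21 | bis-ozonide of 20: each vinyl group as a 1,2,4-trioxolan-3-yl group, trioxolane carbon unassigned (not isolated) | COc1cc([C@@H](O)[C@H](C5OCOO5)c2cc(C[C@@H]3COC(=O)[C@H]3Cc3cc(OC)c4c(c3)[C@@H](C6OCOO6)[C@H](c3ccc(OCc5ccccc5)c(OC)c3)O4)cc(OC)c2OCc2ccccc2)ccc1OCc1ccccc1 | intermediate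
22 | dialdehyde: each vinyl group of 20 as a formyl group, configuration unchanged (not isolated) | COc1cc([C@@H](O)[C@H](C=O)c2cc(C[C@@H]3COC(=O)[C@H]3Cc3cc(OC)c4c(c3)[C@@H](C=O)[C@H](c3ccc(OCc5ccccc5)c(OC)c3)O4)cc(OC)c2OCc2ccccc2)ccc1OCc1ccccc1 | intermediate
23 | (3S,4S)-4-{4-(benzyloxy)-3-[(1S,2S)-1-(4-benzyloxy-3-methoxyphenyl)-1,3-dihydroxypropan-2-yl]-5-methoxybenzyl}-3-{[(2R,3S)-2-(4-benzyloxy-3-methoxyphenyl)-3-(hydroxymethyl)-7-methoxy-2,3-dihydrobenzofuran-5-yl]methyl}dihydrofuran-2(3H)-one | COc1cc([C@@H](O)[C@H](CO)c2cc(C[C@@H]3COC(=O)[C@H]3Cc3cc(OC)c4c(c3)[C@@H](CO)[C@H](c3ccc(OCc5ccccc5)c(OC)c3)O4)cc(OC)c2OCc2ccccc2)ccc1OCc1ccccc1 | intermediate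
24 | (3S,4S)-4-{3-[(1S,2S)-1,3-dihydroxy-1-(4-hydroxy-3-methoxyphenyl)propan-2-yl]-4-hydroxy-5-methoxybenzyl}-3-{[(2R,3S)-2-(4-hydroxy-3-methoxyphenyl)-3-(hydroxymethyl)-7-methoxy-2,3-dihydrobenzofuran-5-yl]methyl}dihydrofuran-2(3H)-one (CNP0199264.1) | COc1cc([C@@H](O)[C@H](CO)c2cc(C[C@@H]3COC(=O)[C@H]3Cc3cc(OC)c4c(c3)[C@@H](CO)[C@H](c3ccc(O)c(OC)c3)O4)cc(OC)c2O)ccc1O | target

## Step count and least certain steps

Total step count: 15. Longest linear sequence: 12 steps (steps 4 to 15, from 1 through 5, 7, 8, 10, 11, 13, 15, 18, 19, 20 and 23 to 24). The ring B branch (steps 1 to 3) joins at step 8.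

**Step 11 (key step).** The most likely failure is a slow or weakly selective catalysed addition. The γ-aryl groups carry ortho oxygen substituents (the silyl ether is the larger one) that crowd the chair transition state, and the aldehyde is electron-rich and therefore a poor electrophile. The reaction may then need temperatures at which the uncatalysed, non-enantioselective addition competes, or may stall after the first arm. The fallback replaces catalyst control by reagent control; it sets out from 13 and comes back at 18. Compound 13 is borylated with B2(OH)4 (Pd(MeCN)4(BF4)2, DMSO/MeOH) to the bis(allylboronic acid) F1. F1 is esterified with diisopropyl (2R,3R)-tartrate (MgSO4, toluene) to the bis(tartrate allylboronate) F2. F2 is added to 16 in toluene over 4 Å MS at −78 °C. The tartrate esters direct attack to the si face of the aldehyde through the same chair, which gives the (1S,2R) anti arms, and aqueous work-up returns 18.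

**Step 13.** The risk is unselective activation. The ring A arm carbinol can also form an oxyphosphonium species, and because it is a p-benzyloxybenzylic position it may ionise, which leads to elimination towards the conjugated diene or to capture by the neighbouring benzyl ether oxygen; E2 loss of the acidic C8'–H is a second leak. The fallback changes the closure to an acid-mediated ionisation in which the ring A arm is thermodynamically self-correcting; it sets out from 18 and comes back at 23.
- Compound 18 is ozonised and reduced as in step 14 to the tetraol silyl ether F3.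
- TBAF/AcOH frees the phenol tetraol F4.
- F4 is treated with 2,2-dimethoxypropane and camphorsulfonic acid (cat.) in CH2Cl2. The ring A arm is held as its trans-4,5-diequatorial acetonide, the stable isomer, which corresponds to the required (7S,8S) arm, so that reversible ionisation at C7 returns to the same configuration. On the ring B arm the benzylic C7'–O bond ionises and is captured by the phenol to give the trans dihydrofuran with free C9'–OH, forming the acetonide F5.
- Aqueous acetic acid at rt removes the acetonide and gives 23.

**Step 14.** The risks are over-oxidation of the alkoxyarenes or benzyl ethers by ozone and, at the aldehyde stage, epimerisation at C8 or C8', retro-aldol cleavage of the ring A arm or eliminative opening of the dihydrofuran. The fallback separates oxidation from cleavage; it sets out from 20 and comes back at 23. Dihydroxylation with OsO4 (cat.) and N-methylmorpholine N-oxide in acetone/H2O gives the bis(1,2-diol) F6. F6 is cleaved with NaIO4 in THF/pH 7 buffer at 0 °C to 22, which is reduced at once with NaBH4 to 23.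

**Step 10.** The risks are allyl–allyl coupling of product with the π-allylpalladium intermediate, protodeboronation in methanol, methyl ether formation at the ionisable cinnamyl positions, and loss of (E)-purity. The fallback uses a pre-activated leaving group and a zerovalent palladium catalyst in an aprotic medium; it sets out from 13 and comes back at 15. Acetylation (Ac2O, pyridine, DMAP) gives the bis(allylic acetate) F7, which undergoes Miyaura-type allylic borylation with 14 and Pd2(dba)3 in DMSO at 50 °C to give 15.

**Step 15.** The risk is hydrogenolysis beyond the benzyl ethers: reductive loss of the benzylic C7–OH, which becomes more labile once its para phenol is free, or opening of the C2–O1 bond. The fallback shields the hydroxyl groups first; it sets out from 23 and comes back at 24. Silylation with TBSOTf and 2,6-lutidine gives the tris(tert-butyldimethylsilyl) ether F8. Hydrogenolysis (H2, Pd/C) gives the triphenol F9, whose bulky benzylic silyl ether resists reduction. TBAF/AcOH then gives 24.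

## Further compounds

F1 | step 11 | bis(allylboronic acid): 13 with each CH2OH replaced by CH2B(OH)2 | COc1cc(C[C@@H]2COC(=O)[C@H]2Cc2cc(OC)c(O[Si](C(C)C)(C(C)C)C(C)C)c(/C=C/CB(O)O)c2)cc(/C=C/CB(O)O)c1OCc1ccccc1
F2 | step 11 | bis(tartrate allylboronate): F1 esterified at each boron with diisopropyl (2R,3R)-tartrate | COc1cc(C[C@@H]2COC(=O)[C@H]2Cc2cc(OC)c(O[Si](C(C)C)(C(C)C)C(C)C)c(/C=C/CB3O[C@@H](C(=O)OC(C)C)[C@H](C(=O)OC(C)C)O3)c2)cc(/C=C/CB2O[C@@H](C(=O)OC(C)C)[C@H](C(=O)OC(C)C)O2)c1OCc1ccccc1
F3 | step 13 | tetraol silyl ether: 18 with both vinyl groups replaced by CH2OH | COc1cc([C@@H](O)[C@H](CO)c2cc(C[C@@H]3COC(=O)[C@H]3Cc3cc(OC)c(O[Si](C(C)C)(C(C)C)C(C)C)c(c3)[C@@H](CO)[C@H](O)c3ccc(OCc4ccccc4)c(OC)c3)cc(OC)c2OCc2ccccc2)ccc1OCc1ccccc1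
F4 | step 13 | phenol tetraol: F3 without the triisopropylsilyl group | COc1cc([C@@H](O)[C@H](CO)c2cc(C[C@@H]3COC(=O)[C@H]3Cc3cc(OC)c(O)c(c3)[C@@H](CO)[C@H](O)c3ccc(OCc4ccccc4)c(OC)c3)cc(OC)c2OCc2ccccc2)ccc1OCc1ccccc1
F5 | step 13 | acetonide of 23: ring A arm as (4S,5S)-2,2-dimethyl-1,3-dioxane, ring B arm as trans dihydrofuran with free CH2OH | COc1cc([C@H]5OC(C)(C)OC[C@@H]5c2cc(C[C@@H]3COC(=O)[C@H]3Cc3cc(OC)c4c(c3)[C@@H](CO)[C@H](c3ccc(OCc6ccccc6)c(OC)c3)O4)cc(OC)c2OCc2ccccc2)ccc1OCc1ccccc1
F6 | step 14 | bis(1,2-diol): 20 with each vinyl group as CH(OH)CH2OH, new carbinol centres unassigned | COc1cc([C@@H](O)[C@H](C(O)CO)c2cc(C[C@@H]3COC(=O)[C@H]3Cc3cc(OC)c4c(c3)[C@@H](C(O)CO)[C@H](c3ccc(OCc5ccccc5)c(OC)c3)O4)cc(OC)c2OCc2ccccc2)ccc1OCc1ccccc1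
F7 | step 10 | bis(allylic acetate) of 13 | COc1cc(C[C@@H]2COC(=O)[C@H]2Cc2cc(OC)c(O[Si](C(C)C)(C(C)C)C(C)C)c(/C=C/COC(C)=O)c2)cc(/C=C/COC(C)=O)c1OCc1ccccc1
F8 | step 15 | tris(tert-butyldimethylsilyl) ether of 23 at C7–OH, C9–OH and C9'–OH | COc1cc([C@@H](O[Si](C)(C)C(C)(C)C)[C@H](CO[Si](C)(C)C(C)(C)C)c2cc(C[C@@H]3COC(=O)[C@H]3Cc3cc(OC)c4c(c3)[C@@H](CO[Si](C)(C)C(C)(C)C)[C@H](c3ccc(OCc5ccccc5)c(OC)c3)O4)cc(OC)c2OCc2ccccc2)ccc1OCc1ccccc1
F9 | step 15 | tris(tert-butyldimethylsilyl) ether of 24 with three free phenols | COc1cc([C@@H](O[Si](C)(C)C(C)(C)C)[C@H](CO[Si](C)(C)C(C)(C)C)c2cc(C[C@@H]3COC(=O)[C@H]3Cc3cc(OC)c4c(c3)[C@@H](CO[Si](C)(C)C(C)(C)C)[C@H](c3ccc(O)c(OC)c3)O4)cc(OC)c2O)ccc1O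
A1 | alternative 1 | 3-{[(1R,2S)-1-(4-benzyloxy-3-methoxyphenyl)-2-[(tert-butyldimethylsilyloxy)methyl]but-3-yn-1-yl]oxy}-6-chloro-4-methoxypyridazine | COc1cc(Cl)nnc1O[C@@H](c1ccc(OCc2ccccc2)c(OC)c1)[C@H](CO[Si](C)(C)C(C)(C)C)C#C
A2 | alternative 1 | (2R,3S)-2-(4-benzyloxy-3-methoxyphenyl)-3-[(tert-butyldimethylsilyloxy)methyl]-5-chloro-7-methoxy-2,3-dihydrobenzofuran | Clc1cc(OC)c2c(c1)[C@@H](CO[Si](C)(C)C(C)(C)C)[C@H](c1ccc(OCc3ccccc3)c(OC)c1)O2
A3 | alternative 2 | 2-[(E)-2-(4-benzyloxy-3-methoxyphenyl)ethenyl]-6-methoxy-4-{[(3S)-5-oxotetrahydrofuran-3-yl]methyl}phenyl pivalate | COc1cc(C[C@@H]2COC(=O)C2)cc(/C=C/c2ccc(OCc3ccccc3)c(OC)c2)c1OC(=O)C(C)(C)C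
A4 | alternative 2 | 2-[(4S,5S)-4-(4-benzyloxy-3-methoxyphenyl)-1,3-dioxan-5-yl]-6-methoxy-4-{[(3S)-5-oxotetrahydrofuran-3-yl]methyl}phenyl pivalate | COc1cc(C[C@@H]2COC(=O)C2)cc([C@H]2COCO[C@@H]2c2ccc(OCc3ccccc3)c(OC)c2)c1OC(=O)C(C)(C)C
A5 | alternative 2 | formaldehyde | C=O
A6 | alternative 3 | 3-(4-benzyloxy-3-bromo-5-methoxybenzyl)cyclobutanone | COc1cc(CC2CC(=O)C2)cc(Br)c1OCc1ccccc1
A7 | alternative 3 | (4S)-4-(4-benzyloxy-3-bromo-5-methoxybenzyl)dihydrofuran-2(3H)-one (identical with 10) | COc1cc(C[C@@H]2COC(=O)C2)cc(Br)c1OCc1ccccc1
A8 | alternative 3 | hydrogen peroxide | OO
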